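Readings and results were computed with made-up constants; noise was put on by code.

At 120 min the reading of the epsilon run leaves 62.3 % of its E and 65.7 % of its L unturned, yet Z has not risen beyond the scatter of 1 mM since 90 min, so I look to X.

| flask | E | L | X | time |
|---|---|---|---|---|
| epsilon | 120 mM | 132 mM | 1.20 mM |  |
| zeta | 180 mM | 132 mM | 1.20 mM |  |
| eta | 120 mM | 132 mM | 2.40 mM |  |
| gamma | 120 mM | 66.0 mM | 1.20 mM |  |
| alpha | 120 mM | 132 mM | 1.20 mM | 360 min |

| run | time / min | [Z] / mM |
|---|---|---|
| epsilon run | 6.8 | 11.1 |
| epsilon run | 21 | 27.2 |
| epsilon run | 40 | 35.8 |
| epsilon run | 63 | 41.1 |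
| epsilon run | 90 | 46.6 |
| epsilon run | 120 | 45.3 |
| zeta run | 6.8 | 11.3 |
| zeta run | 21 | 27.7 |
| zeta run | 40 | 35.3 |
| zeta run | 63 | 42.9 |
| zeta run | 90 | 47.2 |
| zeta run | 120 | 48.0 |
| eta run | 6.8 | 28.9 |
| eta run | 21 | 65.9 |
| eta run | 40 | 90.4 |
| eta run | 63 | 104.0 |
| eta run | 90 | 110.7 |
| eta run | 120 | 115.7 |
| gamma run | 6.8 | 7.8 |
| gamma run | 21 | 22.4 |
| gamma run | 40 | 31.5 |
| gamma run | 63 | 39.6 |
| gamma run | 90 | 44.4 |
| gamma run | 120 | 45.7 |

(standard deviation of a reading: 1 mM)

- the power of [X] that the first rate follows, about the charge of the epsilon run; measure it at two percent of E made into Z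
- the power of [L] that the first rate follows, about the charge of the epsilon run; measure it at two percent of E made into Z
- Z in the alpha run at 360 min, as a share of the E charged

- Overall: E + L -> Z, with X as catalyst.
- Constant volume, constant temperature.
- The analysis sees a species whether free or bound.
- An order is taken over about fifteen percent of the charge, up and down.

I begin with the level at which Z stops. The epsilon run reads 46.6 mM and 45.3 mM at its last times, and the zeta run, with 180 mM of E, reads 47.2 mM and 48.0 mM, so I pool them as 46.8 mM.

Now I work with the fraction left to be made and not the fraction made. If that fraction falls exponentially, the reading at 40 min gives a lifetime of 27.6 min. Correcting the pooled level for what was still to come at its mean time gives a final Z of 47.8 mM, which is 39.9 % of the E charged. The alpha run has the epsilon charge, and at 360 min this lifetime puts its fraction left to be made at <0.001 %, so I commit to that share.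

Next I suppose that a fixed amount of X is lost at the start and that the rate follows the rest. I call the live share the part of the X charged in the epsilon run that survives this loss, a catalyst poisoning. Doubling X then multiplies the rate by (1+s)/s, where s is that share, and the power of [X] at the charge is 1/s. The first readings give a ratio of 2.60, so the power is 1.60.

That ratio is the weak link, since it rests on a single reading from each of two bending curves. I reforge it from fractions left. The whole epsilon curve gives a starting rate of 1.73 mM min⁻¹. The fraction of E left at the first reading of the eta run gives 4.86 mM min⁻¹. The ratio becomes 2.80, the live share 0.554, and the power 1.81. For L, the first readings of the gamma and epsilon runs give 0.509 across the halving, which I hold loosely.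

The forecast gives 1.5 for the power of [X], 0.42 for the power of [L] and 41 % for the alpha run, with the suggestion that “a fixed poison removes about 0.45 mM X”.

The flask gives 2.0 for the power of [X], 0.099 for the power of [L] and 39.8 % for the alpha run.

    X + E → XE (76.80 M⁻¹ min⁻¹)
    XE + L → Oz (230.4 M⁻¹ min⁻¹)
    Oz → Z + X (4.944 min⁻¹)
    X + Vy → Jy
    X + E → Jy + E (1.008 M⁻¹ min⁻¹)

By my rule, that power of [X] means a live share of 0.492, where I had 0.554. At mixing in the epsilon run, Vy takes 0.573 mM of the X, and the rest cycles through XE and Oz to Z while E and L are there. Alongside that cycle, X + E gives Jy + E, and at 360 min the alpha run stands at 39.8 % of its E turned to Z, with 60.2 % of that E not turned. Carried to the eta run, my live share and lifetime put half of its E at 16.4 min, and the eta run reaches it at 17.5 min.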